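(The rate constants were drawn at random within sensible limits.)

Every partner you charge stays on the books: it is free, dormant form, second product, third product, or carried inside target and inside side product made from target.

common to all: starting material 0.018 M; second substrate 1.00 equiv; protic impurity 0.360 mM; time 30 h
- epsilon: partner 1.80 equiv; third substrate 0.500 equiv; everything together at the start
- beta: partner 1.80 equiv; third substrate 0.500 equiv (fed, over 20 h); all else is in the flask from the start; the feed brings no volume worth counting
- theta: partner 1.80 equiv (fed, over 20 h); third substrate 0.500 equiv; all else is in the flask from the start; the feed brings no volume worth counting

* which flask leads in share of target in target plus side product ("all alike" within 1.5 percentage points) (epsilon / beta / theta / all alike)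
* share of target in target plus side product at the end, epsilon
* share of target in target plus side product at the end, beta
* share of target in target plus side product at the end, theta

- in percentages every species weighs as the starting material in it: one side product counts as two
- run time (epsilon): 30 h

    starting material + partner → target (k1 = 0.0051 L mol⁻¹ s⁻¹)
    starting material + target → side product (k2 = 3.1 × 10⁻⁴ L mol⁻¹ s⁻¹)
    partner ⇌ dormant form (K3 = 0.98, k3 = 1.8 × 10⁻⁶ s⁻¹)
    second substrate + partner → second product (k4 = 0.0021 L mol⁻¹ s⁻¹)
    third substrate + partner → third product (k5 = 0.0053 L mol⁻¹ s⁻¹)
    third substrate + protic impurity → quenched substrate (k6 = 0.020 L mol⁻¹ s⁻¹)

Here is my own reckoning, drawn as the curve of [target] in epsilon.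

1. The budget. You charge 32.4 mM of partner, while the three substrates ask for 45.0 mM, which is more than the charge. Partner is therefore the limiting reagent.

2. The start. In epsilon, [target] rises at 10.7 mM h⁻¹, and about half of the partner used at first goes to target.

3. The crossing. Target is made at a rate proportional to [starting material][partner] and lost at a rate proportional to [starting material][target], so [starting material] cancels. The making constant is 16.5 times the losing one; this is the selectivity factor. The curve therefore tops out when [partner] equals [target] divided by that factor. With [target] at the full charge of starting material, this gives the balance partner, the [partner] below which target is lost faster than it is made: 1.09 mM.

4. The knee and the level. Epsilon starts at 29.7 times the balance partner. As [partner] sinks toward it, the curve bends flat, then tips down, and any starting material still present pairs with target until that starting material is gone.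

5. The order. The half-life of third substrate at charged partner is 1.12 h, shorter than the 20 h of the feed in beta, so in beta, as long as [partner] stands near its charge, third substrate is used about as it comes and takes partner more slowly than in epsilon at the start. In theta, with the substrates near their charge, feed against consumption holds [partner] near 2.54 mM, just 2.33 times the balance partner. I commit to beta, then epsilon, then theta, without percentages.

The forecast names beta and gives 82 % for epsilon, 88 % for beta and 80 % for theta, holding that “Side product forms whenever starting material and target coexist, especially once partner runs low.”

The simulation gives beta, with 82.8 % for epsilon, 88.4 % for beta and 80.2 % for theta.

Taking the loss of third substrate + partner to third product out of the runs narrows the gap between beta and theta from 8.2 percentage points to 5.9 points, so that step is a part of the lead of beta, not its main part. In theta, mean [partner] over the first 20 h was 0.00345 M, 3.17 times the balance partner of 1.09 mM. A neighbour of theta charged with 4.50 equiv of partner still holds 33.3 mM at 30.0 h, far above the balance partner. Its share is 91.2 %, higher than the 88.4 % of beta.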